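## Analysis of the target

The target is a hexacyclic polyphenol: a 3,5-dihydroxyphenyl ring (ring A) is bound through an ether oxygen to a pentaoxygenated benzene (ring B), which is fused through a 1,4-dioxin (ring C) to the central benzene (ring D) of a dibenzofuran (furan ring E, phloroglucinol-type ring F). Atom labels used throughout: B1 carries the ring A oxygen, B2 and B4 carry free hydroxyls, B3 is CH, and B5 and B6 carry the dioxin oxygens; the B5 oxygen is bound to D6 (dibenzofuran C1, in the bay facing ring F) and the B6 oxygen to D1 (dibenzofuran C2), D2 (C3) carries a hydroxyl, D4 the furan oxygen and D5 the bond to F6. There is no stereocentre and no stereogenic axis, so the problem is one of constitution only: seven aryl ether bonds and one biaryl bond have to be placed without ambiguity. The seven free phenols on electron-rich rings are sensitive to air, base and oxidants, so five are carried as methyl ethers to the last step and the two on ring B are freed one step earlier. The difficulty lies in ring B and in the direction of the dioxin: five oxygens on one benzene cannot be introduced by electrophilic chemistry, and the unsymmetrical catechol of ring D can join ring B in two orientations. The strategy rests on the positions of the B2 and B4 hydroxyls, which are meta to each other and each ortho or para to B1 and B5: formyl groups at B2 and B4 turn fluorides at B1 and B5 into leaving groups and are afterwards converted into these hydroxyls by oxygen insertion. B6 is meta to both formyl groups and gains nothing from them, and a catechol monoether on the doubly activated B5 with a free neighbouring phenoxide could pass its aryl group from one oxygen to the other (Smiles rearrangement) before a slow closure at B6. The B6–O–D1 bond is therefore made first, by copper catalysis on a ring B piece with masked formyl groups, and the dioxin is closed afterwards at an activated carbon, where the two fluorides are equivalent by symmetry.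

## Retrosynthetic reasoning

25 to 24. The last disconnection removes the five O-methyl groups of 24. Methyl ethers are kept on rings A, D and F because they survive organolithium reagents, copper, palladium, peracid and base, and a boron Lewis acid removes all of them at once, so the seven free phenols exist only in the final compound.

24 to 22 (key disconnection). The aryl C–O bonds at B2 and B4 of 24 are cut and replaced by C–CHO, which leads through bis-formate 23 to dialdehyde 22. They are cut here because B2 and B4 are the only positions of ring B that are ortho or para to B1 and B5, so formyl groups at these two carbons serve twice: first as activating groups, then as precursors of the hydroxyls. The forward reaction has to insert one oxygen between the ring carbon and the formyl carbon at both sites.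

22 to 19 and 20. The B1–O bond to ring A and the B5–O bond to D6 are cut next. Both carbons are ortho to one formyl group and para to the other, so both bonds can be made by displacement of fluoride. In 19 the two fluorines are related by the mirror plane of ring B through B6 and B3, so the D6 phenoxide gives the same fluoro dioxin 21 whichever one it attacks, and 20 takes the fluorine that is left. The ring closure is in this way an attack at an activated carbon and outruns any aryl migration.

19 to 18, then 17 and 7. The B6–O–D1 bond is cut next. B6 is meta to both formyl groups, so no substitution logic applies, and the bond is made by a copper-catalysed coupling of bromide 7 with phenol 17. In 7 the formyl groups are present as dimethyl acetals, which keeps the fluorines inert during the coupling. In 17 only the D1 hydroxyl is free and the D6 oxygen is a methoxymethyl ether. One acid treatment converts 18 into 19.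

7 to 4 to 1. The two formyl carbons of 7 are disconnected to leave 1. Each fluorine acidifies the hydrogen next to it, so two rounds of lithiation and formylation, with acetal protection in between (4), place the formyl carbons exactly at B2 and B4.

17 to 16 to 15. The benzyl group of 16 is removed last in this branch, and the D5–F6 bond of 16 is cut to give bromide 15. The bromine fixes the site on ring D, and the two ortho positions of ring F in 15 are equivalent, so a palladium-catalysed ring closure can give only one dibenzofuran.

15 to 13 and 14. The D4–O–F1 diaryl ether is cut to phenol 13 and boronic acid 14. A copper-mediated coupling at room temperature is chosen because it leaves the aryl bromide of 13 untouched.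

13 to 11, 10, 9 and 8. The D4 hydroxyl of 13 is traced back to the formyl group of 11 through formate 12, the same oxygen insertion as in the key step. The formyl group of 8 is what tells the two catechol oxygens apart: the hydroxyl para to it is benzylated first (9), the remaining hydroxyl directs bromine to its only free ortho carbon, D5 (10), and is then protected (11). The D1 and D6 oxygens are thereby different from the third step on, which steps 10 and 12 require.

## Alternatives that were turned down

Alternative 1: Ring B is not taken from an arene but made from a four-membered ring, so the disconnection is the B2–B3 carbon–carbon bond. Cyclobutenone A2, which carries the ring A ether and the dibenzofuranyl ether on its two alkene carbons and a hydroxyl and a 1-ethoxyvinyl group on the saturated carbon, would be heated. Electrocyclic opening gives a dienylketene, a 6π ring closure joins the ketene carbon to the vinyl CH2, and tautomerisation gives hydroquinone A1.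
- For: all five oxygens of ring B are in place before the ring becomes aromatic, the step needs no reagent, and it does not depend on an oxidation of an electron-rich molecule. On this last point it is stronger than the chosen route.
- Against: A2 has to come from cyclobutenedione A3, in which two different aryloxy groups sit on neighbouring carbons. The enol ether nucleophile must add to only one of two nearly equal carbonyl groups, and addition to the other exchanges the two aryl ethers in A1. Aryloxy groups on such a dione are vinylogous esters and exchange easily.
- Against: after A1 the dioxin is still open. An intramolecular copper coupling of a ring B hydroxyl with the bromide on ring D must follow in the presence of an air-sensitive hydroquinone, and the ethyl ether must later be cleaved with the methyl ethers.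
- Comparison: the chosen strategy has no such regiochemical question, because bromide 7 is symmetric and its ring B comes from two formylations of a bought arene. In place of the reagent-free ring synthesis it offers oxygens that are each placed by a substitution whose site is fixed by a leaving group.

Alternative 2: The furan ring is cut last, at the D5–F6 carbon–carbon bond and the F1–O bond. O-Aryl hydroxylamine A5, with the N–O unit on D4 of the finished dioxin, would be condensed under strong acid with phloroglucinol A6 reacting as a ketone. The O-aryl oxime ether undergoes a [3,3]-sigmatropic shift that makes the D5–F6 bond, the freed D4 hydroxyl adds to the imine carbon, and the nitrogen is lost, which gives A4 with both ring F hydroxyls free.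
- For: it is stronger than the chosen route in convergence and in economy of protecting groups. The dibenzofuran is made at the end from the simplest source of ring F, and ring F needs no methyl ethers.
- Against: D4–O in A5 has two free ortho carbons, D3 next to the methoxy group and D5 next to the dioxin oxygen. The shift can go to either, nothing in A5 clearly prefers D5, and the D3 product is the linear isomer.
- Against: A6 can condense more than once, strong acid is applied to a polyether with five electron-rich rings, and A5 needs an aryl–O–N bond on a hindered phenol and has a weak N–O bond.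
- Comparison: in the chosen route the same bond is fixed by the bromine of 10, placed ortho to the one free hydroxyl of 9 and carried to 15. The constitution of the dibenzofuran is not in doubt, and it is built early on small molecules.

Alternative 3: The B5–O bond of the dioxin is disconnected oxidatively. In phenol A8 the B6–O–D1 diaryl ether is present, B5 is unsubstituted, and B2 and D6 each carry a free hydroxyl. A hypervalent iodine oxidant in a fluorinated alcohol would oxidise the B2 phenol, the D6 hydroxyl would add to B5, para to it, and rearomatisation would give A7.
- For: it is stronger in step economy for ring B, which needs no activating groups that must later be converted, and it follows the likely biosynthesis.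
- Against: A8 contains rings that are oxidised as easily as the B2 phenol, above all the D6 phenol on trioxygenated ring D. The product A7 is a para-alkoxyphenol and is oxidised more readily than A8, and intermolecular coupling and capture by solvent compete with a closure onto a carbon flanked by two oxygens.
- Against: A8 still needs the hindered B6–O–D1 ether and a ring B with its oxygens in three different states, so the hardest bond of the chosen route is not avoided.
- Comparison: the chosen strategy closes the same ring by a two-electron substitution at a carbon marked by fluorine. The formyl groups that allow this also place the ring A ether and become the B2 and B4 hydroxyls.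

Key step: step 13

Remark: building blocks 1, 8, 14 and 20 are assumed to be bought; the target has no stereocentre, so no configuration has to be set.

## Route

Step 1
Reactants: 1 2-bromo-1,3-difluorobenzene
Product: 4 2-bromo-4-(dimethoxymethyl)-1,3-difluorobenzene, via (3-bromo-2,4-difluorophenyl)lithium 2 (not isolated), via 3-bromo-2,4-difluorobenzaldehyde 3 (not isolated)
Conditions: LiN(i-Pr)2 (LDA), THF, −78 °C; DMF; AcOH; then HC(OMe)3, TsOH (cat.), MeOH, rt
Reagents that add atoms: N,N-dimethylformamide, CN(C)C=O; trimethyl orthoformate, COC(OC)OC
Why: The lithium amide removes the hydrogen next to fluorine, the only acidic site of 1, and the aryllithium is formylated (fluorine-directed ortho-lithiation); the crude aldehyde is masked at once as its dimethyl acetal so that it survives the second metalation.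

Step 2
Reactants: 4 2-bromo-4-(dimethoxymethyl)-1,3-difluorobenzene
Product: 7 3-bromo-1,5-bis(dimethoxymethyl)-2,4-difluorobenzene, via [3-bromo-5-(dimethoxymethyl)-2,4-difluorophenyl]lithium 5 (not isolated), via 3-bromo-5-(dimethoxymethyl)-2,4-difluorobenzaldehyde 6 (not isolated)
Conditions: LiN(i-Pr)2, THF, −78 °C; DMF; AcOH; then HC(OMe)3, TsOH (cat.), MeOH, rt
Reagents that add atoms: N,N-dimethylformamide, CN(C)C=O; trimethyl orthoformate, COC(OC)OC
Why: The same fluorine-directed lithiation now takes place next to the second fluorine, the only ring hydrogen left that is acidified by an ortho fluorine; acetalisation gives a symmetric bis-acetal in which neither fluorine is activated, as the copper coupling of step 10 requires.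

Step 3
Reactants: 8 3,4-dihydroxy-5-methoxybenzaldehyde
Product: 9 4-(benzyloxy)-3-hydroxy-5-methoxybenzaldehyde
Conditions: BnBr (1 equiv), NaHCO3, NaI (cat.), DMF, 40 °C
Reagents that add atoms: benzyl bromide, BrCc1ccccc1
Why: The hydroxyl para to the formyl group is the more acidic one, so a weak base ionises and alkylates only this oxygen (Williamson ether synthesis controlled by acidity); this oxygen is the future D1 oxygen.

Step 4
Reactants: 9 4-(benzyloxy)-3-hydroxy-5-methoxybenzaldehyde
Product: 10 4-(benzyloxy)-2-bromo-3-hydroxy-5-methoxybenzaldehyde
Conditions: NBS, i-Pr2NH (cat.), CH2Cl2, 0 °C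
Reagents that add atoms: N-bromosuccinimide, O=C1CCC(=O)N1Br
Why: Amine-mediated bromination with NBS delivers bromine ortho to a free phenol, and the only free ortho carbon is the one between the hydroxyl and the formyl group (electrophilic aromatic substitution; the related 3-hydroxy-4-methoxybenzaldehyde is brominated at the same site); this carbon is the future D5.

Step 5
Reactants: 10 4-(benzyloxy)-2-bromo-3-hydroxy-5-methoxybenzaldehyde
Product: 11 4-(benzyloxy)-2-bromo-5-methoxy-3-(methoxymethoxy)benzaldehyde
Conditions: MOMCl, i-Pr2NEt, CH2Cl2, 0 °C to rt
Reagents that add atoms: chloromethyl methyl ether, COCCl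
Why: Standard protection of the remaining phenol as its methoxymethyl ether, which is stable to peracid, base, copper and palladium and is later removed by the same acid that frees the ring B aldehydes.

Step 6
Reactants: 11 4-(benzyloxy)-2-bromo-5-methoxy-3-(methoxymethoxy)benzaldehyde
Product: 13 4-(benzyloxy)-2-bromo-5-methoxy-3-(methoxymethoxy)phenol, via 4-(benzyloxy)-2-bromo-5-methoxy-3-(methoxymethoxy)phenyl formate 12 (not isolated)
Conditions: mCPBA, NaHCO3, CH2Cl2, 0 °C to rt; then K2CO3 (cat.), MeOH, rt
Reagents that add atoms: 3-chloroperbenzoic acid, OOC(=O)c1cccc(Cl)c1
Why: Dakin-type Baeyer–Villiger oxidation: the aryl group, which carries a para benzyloxy donor, migrates to oxygen in the peracid adduct, and methanolysis of the formate gives the phenol whose oxygen becomes the furan oxygen.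

Step 7
Reactants: 13 4-(benzyloxy)-2-bromo-5-methoxy-3-(methoxymethoxy)phenol; 14 (3,5-dimethoxyphenyl)boronic acid
Product: 15 2-(benzyloxy)-4-bromo-5-(3,5-dimethoxyphenoxy)-1-methoxy-3-(methoxymethoxy)benzene
Conditions: Cu(OAc)2 (2 equiv), pyridine, 4 Å molecular sieves, CH2Cl2, rt
Reagents that add atoms: none
Why: Chan–Lam coupling forms the diaryl ether at room temperature from the phenol and the arylboronic acid and does not touch the aryl bromide, which is needed in the next step.

Step 8
Reactants: 15 2-(benzyloxy)-4-bromo-5-(3,5-dimethoxyphenoxy)-1-methoxy-3-(methoxymethoxy)benzene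
Product: 16 2-(benzyloxy)-3,7,9-trimethoxy-1-(methoxymethoxy)dibenzo[b,d]furan
Conditions: Pd(OAc)2 (5 mol %), PCy3·HBF4 (10 mol %), K2CO3, DMA, 130 °C
Reagents that add atoms: none
Why: Intramolecular direct arylation: zerovalent palladium inserts into the C–Br bond, ring F is metalated ortho to the ether oxygen by concerted metalation–deprotonation, and reductive elimination closes the furan; the two ortho C–H bonds of ring F are equivalent and the bromide fixes the site on ring D, so one dibenzofuran is expected.

Step 9
Reactants: 16 2-(benzyloxy)-3,7,9-trimethoxy-1-(methoxymethoxy)dibenzo[b,d]furan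
Product: 17 3,7,9-trimethoxy-1-(methoxymethoxy)dibenzo[b,d]furan-2-ol
Conditions: H2 (1 atm), Pd/C, EtOAc–MeOH, rt
Reagents that add atoms: none
Why: Hydrogenolysis cleaves only the benzyl ether and frees the D1 hydroxyl, the oxygen that has to end on B6, while the D6 oxygen stays protected.

Step 10
Reactants: 17 3,7,9-trimethoxy-1-(methoxymethoxy)dibenzo[b,d]furan-2-ol; 7 3-bromo-1,5-bis(dimethoxymethyl)-2,4-difluorobenzene
Product: 18 2-[3,5-bis(dimethoxymethyl)-2,6-difluorophenoxy]-3,7,9-trimethoxy-1-(methoxymethoxy)dibenzo[b,d]furan
Conditions: CuI (10 mol %), picolinic acid (20 mol %), K3PO4, DMSO, 90 °C, argon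
Reagents that add atoms: none
Why: Ullmann-type copper-catalysed O-arylation with picolinic acid as ligand, a system suited to ortho-substituted phenols and aryl halides; with both formyl groups masked the fluorines are inert, so only the C–Br bond reacts and the ether is formed at the carbon that the formyl groups cannot activate.

Step 11
Reactants: 18 2-[3,5-bis(dimethoxymethyl)-2,6-difluorophenoxy]-3,7,9-trimethoxy-1-(methoxymethoxy)dibenzo[b,d]furan
Product: 19 4,6-difluoro-5-[(1-hydroxy-3,7,9-trimethoxydibenzo[b,d]furan-2-yl)oxy]benzene-1,3-dicarbaldehyde
Conditions: 3 M aq. HCl, THF, 45 °C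
Reagents that add atoms: water, O
Why: Aqueous acid hydrolyses both dimethyl acetals and the methoxymethyl ether in one operation, so the two activating formyl groups and the D6 hydroxyl are unmasked together and only under acidic conditions, where the phenol does not yet attack.

Step 12
Reactants: 19 4,6-difluoro-5-[(1-hydroxy-3,7,9-trimethoxydibenzo[b,d]furan-2-yl)oxy]benzene-1,3-dicarbaldehyde; 20 3,5-dimethoxyphenol
Product: 22 hexacyclic ring B dialdehyde, via fluoro dioxin dialdehyde 21 (not isolated)
Conditions: Cs2CO3, DMF, 0 °C to rt; then 20, Cs2CO3, 50 °C
Reagents that add atoms: none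
Why: Two nucleophilic aromatic substitutions: the D6 phenoxide displaces one of the two equivalent fluorides, each ortho to one formyl group and para to the other, and closes the six-membered dioxin ring; the phenoxide of 20 then displaces the remaining fluoride at B1. Because ring B of 19 is symmetric and B6, meta to both formyl groups, is not open to ipso attack, only one constitution can form.

Step 13
Reactants: 22 hexacyclic ring B dialdehyde
Product: 24 pentamethyl ether of the target with free B2 and B4 hydroxyls, via bis-formate 23 (not isolated)
Conditions: mCPBA (3 equiv), NaHCO3 (solid), CH2Cl2, 0 °C to rt; aq. Na2S2O3 wash; then K2CO3 (cat.), MeOH, 0 °C, argon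
Reagents that add atoms: 3-chloroperbenzoic acid, OOC(=O)c1cccc(Cl)c1
Why: The peracid adds to each formyl group to give a peroxy hemiacetal, in which the ring B carbon migrates from carbon to oxygen with loss of 3-chlorobenzoate to give bis-formate 23; mild methanolysis then frees the two phenols. This is the Dakin/Baeyer–Villiger oxidation of alkoxy- and aryloxybenzaldehydes, a standard way to turn the formyl group of a diaryl ether made by fluoride displacement into a hydroxyl. No ring is closed and no stereocentre is formed; the two new bonds are the aryl C–O bonds at B2 and B4. The step needs aryl migration and not hydride migration, which would give carboxylic acids: each formyl-bearing carbon has an ether oxygen ortho and another para (those on B1 and B5), and their lone pairs stabilise the electron-poor migrating carbon. It also needs attack at the aldehydes and not on the trioxygenated rings A and F: carbonyl addition is fast at 0 °C, solid NaHCO3 keeps the medium from turning acidic, and the new phenols stay masked as formates until the excess peracid has been destroyed. The formates are cleaved under argon because the dihydroxy product is easily oxidised.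

Step 14
Reactants: 24 pentamethyl ether of the target with free B2 and B4 hydroxyls
Product: 25 target CNP0256302.0
Conditions: BBr3 (excess), CH2Cl2, −78 °C to rt; MeOH, then H2O
Reagents that add atoms: none
Why: BBr3 cleaves aryl methyl ethers by complexation at oxygen and attack of bromide at the methyl carbon, whereas the diaryl ether, dioxin and furan C–O bonds offer no sp3 carbon and stay intact; an excess is needed for five ethers next to two free phenols.

## Compound list

1 | 2-bromo-1,3-difluorobenzene | Fc1cccc(F)c1Br | starting material
2 | (3-bromo-2,4-difluorophenyl)lithium | [Li]c1ccc(F)c(Br)c1F | intermediate (not isolated)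
3 | 3-bromo-2,4-difluorobenzaldehyde | O=Cc1ccc(F)c(Br)c1F | intermediate (not isolated)
4 | 2-bromo-4-(dimethoxymethyl)-1,3-difluorobenzene | COC(OC)c1ccc(F)c(Br)c1F | intermediate
5 | [3-bromo-5-(dimethoxymethyl)-2,4-difluorophenyl]lithium | [Li]c1cc(C(OC)OC)c(F)c(Br)c1F | intermediate (not isolated)
6 | 3-bromo-5-(dimethoxymethyl)-2,4-difluorobenzaldehyde | O=Cc1cc(C(OC)OC)c(F)c(Br)c1F | intermediate (not isolated)
7 | 3-bromo-1,5-bis(dimethoxymethyl)-2,4-difluorobenzene | COC(OC)c1cc(C(OC)OC)c(F)c(Br)c1F | intermediate
8 | 3,4-dihydroxy-5-methoxybenzaldehyde | COc1cc(C=O)cc(O)c1O | starting material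
9 | 4-(benzyloxy)-3-hydroxy-5-methoxybenzaldehyde | COc1cc(C=O)cc(O)c1OCc1ccccc1 | intermediate
10 | 4-(benzyloxy)-2-bromo-3-hydroxy-5-methoxybenzaldehyde | COc1cc(C=O)c(Br)c(O)c1OCc1ccccc1 | intermediate
11 | 4-(benzyloxy)-2-bromo-5-methoxy-3-(methoxymethoxy)benzaldehyde | COCOc1c(Br)c(C=O)cc(OC)c1OCc1ccccc1 | intermediate
12 | 4-(benzyloxy)-2-bromo-5-methoxy-3-(methoxymethoxy)phenyl formate | COCOc1c(Br)c(OC=O)cc(OC)c1OCc1ccccc1 | intermediate (not isolated)
13 | 4-(benzyloxy)-2-bromo-5-methoxy-3-(methoxymethoxy)phenol | COCOc1c(Br)c(O)cc(OC)c1OCc1ccccc1 | intermediate
14 | (3,5-dimethoxyphenyl)boronic acid | COc1cc(OC)cc(B(O)O)c1 | starting material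
15 | 2-(benzyloxy)-4-bromo-5-(3,5-dimethoxyphenoxy)-1-methoxy-3-(methoxymethoxy)benzene | COCOc1c(Br)c(Oc2cc(OC)cc(OC)c2)cc(OC)c1OCc1ccccc1 | intermediate
16 | 2-(benzyloxy)-3,7,9-trimethoxy-1-(methoxymethoxy)dibenzo[b,d]furan | COCOc1c(OCc2ccccc2)c(OC)cc2oc3cc(OC)cc(OC)c3c12 | intermediate
17 | 3,7,9-trimethoxy-1-(methoxymethoxy)dibenzo[b,d]furan-2-ol | COCOc1c(O)c(OC)cc2oc3cc(OC)cc(OC)c3c12 | intermediate
18 | 2-[3,5-bis(dimethoxymethyl)-2,6-difluorophenoxy]-3,7,9-trimethoxy-1-(methoxymethoxy)dibenzo[b,d]furan | COCOc1c(Oc2c(F)c(C(OC)OC)cc(C(OC)OC)c2F)c(OC)cc2oc3cc(OC)cc(OC)c3c12 | intermediate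
19 | 4,6-difluoro-5-[(1-hydroxy-3,7,9-trimethoxydibenzo[b,d]furan-2-yl)oxy]benzene-1,3-dicarbaldehyde | Oc1c(Oc2c(F)c(C=O)cc(C=O)c2F)c(OC)cc2oc3cc(OC)cc(OC)c3c12 | intermediate
20 | 3,5-dimethoxyphenol | COc1cc(O)cc(OC)c1 | starting material
21 | fluoro dioxin dialdehyde: ring B with F at B1, CHO at B2 and B4, B5–O–D6 and B6–O–D1 closing the dioxin; OMe at D2, F3 and F5 of the dibenzofuran | Fc1c(C=O)cc(C=O)c2c1Oc1c(OC)cc3oc4cc(OC)cc(OC)c4c3c1O2 | intermediate (not isolated)
22 | hexacyclic ring B dialdehyde: as 21 with a 3,5-dimethoxyphenoxy group at B1 in place of fluorine | COc1cc(OC)cc(Oc2c(C=O)cc(C=O)c3c2Oc2c(OC)cc4oc5cc(OC)cc(OC)c5c4c2O3)c1 | intermediate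
23 | bis-formate: as 22 with O–CHO at B2 and B4 in place of CHO | COc1cc(OC)cc(Oc2c(OC=O)cc(OC=O)c3c2Oc2c(OC)cc4oc5cc(OC)cc(OC)c5c4c2O3)c1 | intermediate (not isolated)
24 | pentamethyl ether of the target: OH at B2 and B4; OMe at both ring A positions, D2, F3 and F5 | COc1cc(OC)cc(Oc2c(O)cc(O)c3c2Oc2c(OC)cc4oc5cc(OC)cc(OC)c5c4c2O3)c1 | intermediate
25 | CNP0256302.0: heptahydroxy hexacycle (no stereocentre) | Oc1cc(O)cc(Oc2c(O)cc(O)c3c2Oc2c(O)cc4oc5cc(O)cc(O)c5c4c2O3)c1 | target

## Step count and least certain steps

Total: 14 steps. Steps 1, 2, 6, 12 and 13 each join two operations without purification in between. Longest linear sequence: 12 steps (8 to 25, steps 3 to 14). Steps 1 and 2 form a two-step branch that joins at step 10.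

Step 13 (key step). What may go wrong is hydride migration in place of aryl migration, above all in the second oxidation, when the first formyl group has already become a formate and ring B is less electron-rich; this would give carboxylic acids. Oxidation of the trioxygenated rings A and F by excess peracid is the second risk. Fallback: setting out from 22, addition of MeMgBr to both formyl groups should give the bis(1-hydroxyethyl) compound F1, oxidation with Dess–Martin periodinane the diacetyl compound F2, and Baeyer–Villiger oxidation with mCPBA and a little trifluoroacetic acid the diacetate F3, since a methyl ketone has no hydride to migrate and aryl migrates before methyl. Methanolysis with K2CO3 in MeOH comes back to the route at 24.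

Step 10. What may go wrong is slow coupling, because the phenoxide of 17 is flanked by two oxygens and lies next to the bay, with reduction of the C–Br bond of 7 taking over. Fallback: setting out from 17, metal-free O-arylation with (2,6-difluorophenyl)(2,4,6-trimethoxyphenyl)iodonium tosylate F4 and t-BuOK in THF should give the 2,6-difluorophenyl ether F5. F4 is made in one operation from 1,3-difluoro-2-iodobenzene, mCPBA, TsOH and 1,3,5-trimethoxybenzene, and diaryliodonium salts are known to arylate hindered phenols at room temperature. The formyl groups are then introduced as in steps 1 and 2: LiN(i-Pr)2 and DMF give monoaldehyde F6 (lithium amides metalate next to fluorine but not next to methoxy at −78 °C), acetalisation with HC(OMe)3 and pyridinium tosylate gives acetal F7, and a second lithiation and formylation gives aldehyde acetal F8. Aqueous acid as in step 11 comes back to the route at 19.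

Step 4. What may go wrong is loss of site selectivity: bromination para to the hydroxyl, at the carbon next to the methoxy group, or double bromination. Fallback: setting out from 9, protection with MOMCl gives 4-(benzyloxy)-3-methoxy-5-(methoxymethoxy)benzaldehyde F9 and acetalisation its dimethyl acetal F10. Directed ortho-metalation with n-BuLi at −78 °C should then occur at the carbon flanked by the methoxymethoxy and acetal groups, and quenching with 1,2-dibromotetrachloroethane gives bromo acetal F11. Mild hydrolysis of the acetal with pyridinium tosylate in wet acetone comes back to the route at 11.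

Step 8. What may go wrong is slow oxidative addition at a bromide with oxygen substituents on both sides, or strain in the bay that slows ring closure so that reduction of the C–Br bond wins. Fallback: setting out from 11, Suzuki–Miyaura coupling with (2,4-dimethoxyphenyl)boronic acid (Pd(OAc)2, SPhos, K3PO4) should give biaryl aldehyde F12. Oxidation as in step 6 gives biaryl formate F13 and, after methanolysis, biaryl phenol F14. A phenol-directed C–H activation and C–O ring closure catalysed by Pd(OAc)2 with tert-butyl peroxybenzoate as oxidant then forms the furan from the oxygen side and comes back to the route at 16.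

## Further compounds

F1 | step 13 | bis(1-hydroxyethyl) compound: 22 with CH(OH)CH3 at B2 and B4 (mixture of diastereomers, both centres removed in the next step) | COc1cc(OC)cc(Oc2c(C(C)O)cc(C(C)O)c3c2Oc2c(OC)cc4oc5cc(OC)cc(OC)c5c4c2O3)c1
F2 | step 13 | diacetyl compound: 22 with C(O)CH3 at B2 and B4 | COc1cc(OC)cc(Oc2c(C(C)=O)cc(C(C)=O)c3c2Oc2c(OC)cc4oc5cc(OC)cc(OC)c5c4c2O3)c1
F3 | step 13 | diacetate: 24 with OAc at B2 and B4 | COc1cc(OC)cc(Oc2c(OC(C)=O)cc(OC(C)=O)c3c2Oc2c(OC)cc4oc5cc(OC)cc(OC)c5c4c2O3)c1
F4 | step 10 | (2,6-difluorophenyl)(2,4,6-trimethoxyphenyl)iodonium tosylate | COc1cc(OC)c([I+]c2c(F)cccc2F)c(OC)c1.Cc1ccc(S(=O)(=O)[O-])cc1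
F5 | step 10 | 2-(2,6-difluorophenoxy)-3,7,9-trimethoxy-1-(methoxymethoxy)dibenzo[b,d]furan | COCOc1c(Oc2c(F)cccc2F)c(OC)cc2oc3cc(OC)cc(OC)c3c12
F6 | step 10 | 2,4-difluoro-3-{[3,7,9-trimethoxy-1-(methoxymethoxy)dibenzo[b,d]furan-2-yl]oxy}benzaldehyde | COCOc1c(Oc2c(F)ccc(C=O)c2F)c(OC)cc2oc3cc(OC)cc(OC)c3c12
F7 | step 10 | dimethyl acetal of F6 | COCOc1c(Oc2c(F)ccc(C(OC)OC)c2F)c(OC)cc2oc3cc(OC)cc(OC)c3c12
F8 | step 10 | 5-(dimethoxymethyl)-2,4-difluoro-3-{[3,7,9-trimethoxy-1-(methoxymethoxy)dibenzo[b,d]furan-2-yl]oxy}benzaldehyde | COCOc1c(Oc2c(F)c(C=O)cc(C(OC)OC)c2F)c(OC)cc2oc3cc(OC)cc(OC)c3c12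
F9 | step 4 | 4-(benzyloxy)-3-methoxy-5-(methoxymethoxy)benzaldehyde | COCOc1cc(C=O)cc(OC)c1OCc1ccccc1
F10 | step 4 | 2-(benzyloxy)-5-(dimethoxymethyl)-1-methoxy-3-(methoxymethoxy)benzene | COCOc1cc(C(OC)OC)cc(OC)c1OCc1ccccc1
F11 | step 4 | 2-(benzyloxy)-4-bromo-5-(dimethoxymethyl)-1-methoxy-3-(methoxymethoxy)benzene | COCOc1c(Br)c(C(OC)OC)cc(OC)c1OCc1ccccc1
F12 | step 8 | 4-(benzyloxy)-2-(2,4-dimethoxyphenyl)-5-methoxy-3-(methoxymethoxy)benzaldehyde | COCOc1c(-c2ccc(OC)cc2OC)c(C=O)cc(OC)c1OCc1ccccc1
F13 | step 8 | 4-(benzyloxy)-2-(2,4-dimethoxyphenyl)-5-methoxy-3-(methoxymethoxy)phenyl formate | COCOc1c(-c2ccc(OC)cc2OC)c(OC=O)cc(OC)c1OCc1ccccc1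
F14 | step 8 | 4-(benzyloxy)-2-(2,4-dimethoxyphenyl)-5-methoxy-3-(methoxymethoxy)phenol | COCOc1c(-c2ccc(OC)cc2OC)c(O)cc(OC)c1OCc1ccccc1
A1 | alternative 1 | ring B hydroquinone with ring A ether, dibenzofuranyl ether (bromine at D6) and ethyl ether | CCOc1cc(O)c(Oc2cc(OC)cc(OC)c2)c(Oc2c(OC)cc3oc4cc(OC)cc(OC)c4c3c2Br)c1O
A2 | alternative 1 | 4-(1-ethoxyvinyl)-4-hydroxycyclobutenone with the ring A ether at C2 and the dibenzofuranyl ether at C3 (racemic) | C=C(OCC)C1(O)C(=O)C(Oc2cc(OC)cc(OC)c2)=C1Oc1c(OC)cc2oc3cc(OC)cc(OC)c3c2c1Br
A3 | alternative 1 | 3,4-bis(aryloxy)cyclobutene-1,2-dione with the ring A ether and the dibenzofuranyl ether | O=C1C(=O)C(Oc2cc(OC)cc(OC)c2)=C1Oc1c(OC)cc2oc3cc(OC)cc(OC)c3c2c1Br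
A4 | alternative 2 | pentamethyl ether of the target with both ring F hydroxyls free | COc1cc(OC)cc(Oc2c(OC)cc(OC)c3c2Oc2c(OC)cc4oc5cc(O)cc(O)c5c4c2O3)c1
A5 | alternative 2 | O-aryl hydroxylamine: dioxin of rings A to D with O–NH2 at D4 and hydrogen at D5 | COc1cc(OC)cc(Oc2c(OC)cc(OC)c3c2Oc2c(OC)cc(ON)cc2O3)c1
A6 | alternative 2 | phloroglucinol | Oc1cc(O)cc(O)c1
A7 | alternative 3 | hexamethyl ether of the target with the B2 hydroxyl free | COc1cc(OC)cc(Oc2c(O)cc(OC)c3c2Oc2c(OC)cc4oc5cc(OC)cc(OC)c5c4c2O3)c1
A8 | alternative 3 | open-dioxin phenol: B6–O–D1 ether present, hydrogen at B5, free hydroxyls at B2 and D6 | COc1cc(OC)cc(Oc2c(O)cc(OC)cc2Oc2c(OC)cc3oc4cc(OC)cc(OC)c4c3c2O)c1
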